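**Plan**

1. Retrosynthetic cuts: first the acetate C–O bond; then the two quinone C=O groups, back to a 3-methoxy-5-alkylphenol; then the side-chain bond between the benzylic CH2 (C1') and the oxygen-bearing CH (C2').
2. Enabling features: C2' is an sp3 carbon carrying O, H, the undecyl chain and the benzylic CH2, so it can be delivered as a chiral α-oxygenated carbenoid (lithiated dodecyl carbamate) that inserts into the B–CH2 bond of a benzylboronic ester. In the six-membered ring, the carbon between C–OMe and C–alkyl is para to the phenol OH, so para-oxidation gives exactly the 2-methoxy-6-alkyl-1,4-benzoquinone.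
3. Forward order: 3,5-dimethoxybenzyl bromide → benzylboronic ester; 1-dodecanol → carbamate; lithiation–borylation–oxidation joins the halves; then mono-demethylation (the two OMe groups are equivalent), diacetylation, selective release of the phenol and Teuber oxidation. No ring is built; the purchased benzene ring becomes the quinone in the last step.
4. Stereochemistry: the single stereocentre comes from (−)-sparteine/s-BuLi deprotonation, borylation with retention, 1,2-shift with inversion and C–B oxidation with retention, giving (R); no later step touches it.

Key step: step 3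

Remark: (−)-sparteine is taken to remove the pro-S hydrogen of the O-alkyl carbamate, as is general for this base; the (S)-carbenoid then leads to the (R)-carbinol.

**Route**

Step 1
Reactants: 1 3,5-dimethoxybenzyl bromide
Product: 2 2-(3,5-dimethoxybenzyl)-4,4,5,5-tetramethyl-1,3,2-dioxaborolane
Conditions: B2pin2 (1.1 equiv), Pd2(dba)3 (cat.), P(4-MeOC6H4)3 (cat.), KOAc, toluene, 50 °C
Reagents that add atoms: bis(pinacolato)diboron, CC1(C)OB(OC1(C)C)B1OC(C)(C)C(C)(C)O1
Why: Miyaura borylation of a benzylic halide (oxidative addition of Pd(0) into C–Br, acetate-assisted transmetallation with the diboron, reductive elimination) should give the benzylboronic ester, the electron-rich phosphine limiting homocoupling.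

Step 2
Reactants: 3 1-dodecanol
Product: 4 dodecyl N,N-diisopropylcarbamate
Conditions: NaH, THF, 0 °C; then iPr2NCOCl, reflux
Reagents that add atoms: N,N-diisopropylcarbamoyl chloride, CC(C)N(C(C)C)C(Cl)=O
Why: O-carbamoylation of the sodium alkoxide (nucleophilic acyl substitution) should give the base-stable hindered carbamate that later directs the α-lithiation and serves as the leaving group.

Step 3
Reactants: 4 dodecyl N,N-diisopropylcarbamate; 2 2-(3,5-dimethoxybenzyl)-4,4,5,5-tetramethyl-1,3,2-dioxaborolane
Product: 8 (2R)-1-(3,5-dimethoxyphenyl)tridecan-2-ol, via lithiated carbamate 5 (not isolated), via boronate complex 6 (not isolated), via secondary boronic ester 7 (not isolated)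
Conditions: 4 (1.3 equiv), (−)-sparteine, s-BuLi, Et2O, −78 °C, 5 h; 2 (1.0 equiv), −78 °C, 1 h; MgBr2·OEt2, −78 °C → reflux; then 2 M NaOH, 30% H2O2, THF, 0 °C → rt
Reagents that add atoms: sec-butyllithium, CCC(C)[Li] (lithium of 5 and 6); hydrogen peroxide, OO (hydroxyl oxygen of 8)
Why: s-BuLi complexed by (−)-sparteine removes the pro-S hydrogen next to the carbamate oxygen of 4 to give the configurationally stable carbenoid 5, which adds to the empty p orbital of boron in 2 with retention to give boronate 6; on warming with MgBr2 the benzyl group shifts from boron to carbon antiperiplanar to the departing carbamate (1,2-metallate rearrangement, inversion at carbon), forming the ArCH2–CH bond of 7, and alkaline H2O2 then replaces boron by oxygen with retention. The closest known reaction type is the lithiation–borylation of pinacol boronic esters with sparteine-derived lithiated primary alkyl carbamates, a reagent-controlled Matteson-type homologation. No ring is closed. The only new stereocentre, C2 of the tridecyl chain, is set by the reagent: (S)-5 → (S)-6 → (R)-7 → (R)-8, as one retentive and one invertive stereospecific event are followed by a retentive oxidation. The step needs addition of 5 to boron in preference to proton transfer from the acidic benzylic B–CH2 of 2, and migration of the benzyl carbon in preference to a pinacol oxygen. The first should be secured by the low temperature and the unhindered Lewis-acidic primary boronic ester, the second by the higher migratory aptitude of carbon and the Lewis acid activation of the carbamate leaving group.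

Step 4
Reactants: 8 (2R)-1-(3,5-dimethoxyphenyl)tridecan-2-ol
Product: 9 3-[(2R)-2-hydroxytridecyl]-5-methoxyphenol
Conditions: NaSEt (4 equiv), DMF, 140 °C; then aq. HCl
Reagents that add atoms: none
Why: Nucleophilic demethylation of an aryl methyl ether (SN2 of ethanethiolate at the methyl carbon) should stop after one methyl group because the phenoxide formed deactivates the second ether, and the equivalence of the two methoxy groups allows only one monophenol; the stereocentre is not involved.

Step 5
Reactants: 9 3-[(2R)-2-hydroxytridecyl]-5-methoxyphenol
Product: 10 3-[(2R)-2-acetoxytridecyl]-5-methoxyphenyl acetate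
Conditions: Ac2O, pyridine, DMAP (cat.), CH2Cl2, rt
Reagents that add atoms: acetic anhydride, CC(=O)OC(C)=O
Why: DMAP-catalysed acyl transfer (exhaustive O-acetylation) should esterify both hydroxyl groups with retention at the carbinol carbon, since its C–O bond is not broken.

Step 6
Reactants: 10 3-[(2R)-2-acetoxytridecyl]-5-methoxyphenyl acetate
Product: 11 (2R)-1-(3-hydroxy-5-methoxyphenyl)tridecan-2-yl acetate
Conditions: pyrrolidine (2 equiv), MeCN, 0 °C → rt
Reagents that add atoms: none
Why: Chemoselective aminolysis of the aryl ester should free only the phenol, because phenoxide is a far better leaving group than a secondary alkoxide and the hindered alkyl acetate is inert to the amine at room temperature.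

Step 7
Reactants: 11 (2R)-1-(3-hydroxy-5-methoxyphenyl)tridecan-2-yl acetate
Product: 12 (2R)-1-(5-methoxy-3,6-dioxocyclohexa-1,4-dien-1-yl)tridecan-2-yl acetate
Conditions: (KSO3)2NO (2.5 equiv), aq. KH2PO4, acetone, rt
Reagents that add atoms: Fremy's salt (dipotassium nitrosodisulfonate), [K+].[K+].[O]N(S(=O)(=O)[O-])S(=O)(=O)[O-]
Why: Teuber oxidation: the nitroxyl radical abstracts the phenolic hydrogen, a second equivalent couples at the free para carbon (the one between C–OMe and C–alkyl) and loss of imidodisulfonate should give the 1,4-quinone, while the neutral buffer leaves the secondary acetate and the stereocentre untouched.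

**Compound list**

1 | 3,5-dimethoxybenzyl bromide | COc1cc(CBr)cc(OC)c1 | starting material
2 | 2-(3,5-dimethoxybenzyl)-4,4,5,5-tetramethyl-1,3,2-dioxaborolane | COc1cc(CB2OC(C)(C)C(C)(C)O2)cc(OC)c1 | intermediate
3 | 1-dodecanol | CCCCCCCCCCCCO | starting material
4 | dodecyl N,N-diisopropylcarbamate | CCCCCCCCCCCCOC(=O)N(C(C)C)C(C)C | intermediate
5 | (S)-1-lithiododecyl N,N-diisopropylcarbamate (lithiated carbamate, present as its (−)-sparteine complex, not isolated) | CCCCCCCCCCC[C@H]([Li])OC(=O)N(C(C)C)C(C)C | intermediate
6 | lithium [(1S)-1-(N,N-diisopropylcarbamoyloxy)dodecyl](3,5-dimethoxybenzyl)(pinacolato)borate (boronate complex, not isolated) | CCCCCCCCCCC[C@H]([B-]1(Cc2cc(OC)cc(OC)c2)OC(C)(C)C(C)(C)O1)OC(=O)N(C(C)C)C(C)C.[Li+] | intermediate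
7 | 2-[(2R)-1-(3,5-dimethoxyphenyl)tridecan-2-yl]-4,4,5,5-tetramethyl-1,3,2-dioxaborolane (secondary boronic ester, not isolated) | CCCCCCCCCCC[C@H](Cc1cc(OC)cc(OC)c1)B1OC(C)(C)C(C)(C)O1 | intermediate
8 | (2R)-1-(3,5-dimethoxyphenyl)tridecan-2-ol | CCCCCCCCCCC[C@H](Cc1cc(OC)cc(OC)c1)O | intermediate
9 | 3-[(2R)-2-hydroxytridecyl]-5-methoxyphenol | CCCCCCCCCCC[C@H](Cc1cc(O)cc(OC)c1)O | intermediate
10 | 3-[(2R)-2-acetoxytridecyl]-5-methoxyphenyl acetate | CCCCCCCCCCC[C@H](Cc1cc(OC(C)=O)cc(OC)c1)OC(C)=O | intermediate
11 | (2R)-1-(3-hydroxy-5-methoxyphenyl)tridecan-2-yl acetate | CCCCCCCCCCC[C@H](Cc1cc(O)cc(OC)c1)OC(C)=O | intermediate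
12 | (2R)-1-(5-methoxy-3,6-dioxocyclohexa-1,4-dien-1-yl)tridecan-2-yl acetate | CCCCCCCCCCC[C@H](CC1=CC(=O)C=C(OC)C1=O)OC(C)=O | target

**Step count**

Total step count: 7 (steps 1 and 2 are parallel fragment preparations).
Longest linear sequence: 6 steps (step 2 or step 1, then steps 3 to 7).

**Steps most likely to fail**

Step 3. The carbenoid may take a proton from the acidic benzylic CH2 of the boronic ester instead of adding to boron, the 1,2-shift may be sluggish, or the asymmetric deprotonation may be incomplete, each lowering conversion or enantiomeric purity. The fallback takes the stereocentre from a resolved epoxide and forms the aryl–CH2 bond instead. It sets out from 1-dodecanol 3, which is oxidised (TEMPO, NaOCl, KBr, CH2Cl2/H2O, 0 °C) to dodecanal F1. Corey–Chaykovsky methylenation (Me3S+ I−, NaH, DMSO/THF) should give racemic 2-undecyloxirane F2. Jacobsen hydrolytic kinetic resolution ((R,R)-(salen)Co(III)OAc, 0.55 equiv H2O) should hydrolyse the (S)-oxirane and leave (R)-2-undecyloxirane F3. Copper-catalysed opening of F3 at its terminal carbon by 3,5-dimethoxyphenylmagnesium bromide F4 (from 1-bromo-3,5-dimethoxybenzene and Mg; CuI cat., THF, −30 °C) should give alcohol 8, where the fallback rejoins the route.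

Step 7. The nitroxyl radical may couple at an ortho position, leading to o-quinone and coupled material, or the lipophilic phenol may convert slowly in the aqueous medium. The fallback replaces the stoichiometric radical oxidant by a catalytic aerobic oxygenation of a different mechanism: Co(salen) (salcomine), O2, DMF, rt, in which a cobalt-bound superoxide oxygenates the para carbon of the phenoxyl radical. It sets out from 11 and comes back directly at 12; no new compound is made (entry F0).

Step 6. Chemoselectivity between the two esters may be lost, with partial aminolysis of the secondary acetate or incomplete release of the phenol. The fallback reverses the order of oxidation and acylation so that no diester is needed. It sets out from 9, whose Teuber oxidation ((KSO3)2NO, aq. KH2PO4, acetone) should give 2-[(2R)-2-hydroxytridecyl]-6-methoxycyclohexa-2,5-diene-1,4-dione F5. Acetylation of its secondary alcohol (Ac2O, pyridine, DMAP cat., CH2Cl2, 0 °C) comes back to the route at 12.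

**Further compounds**

F1 | step 3 | dodecanal | CCCCCCCCCCCC=O
F2 | step 3 | racemic 2-undecyloxirane | CCCCCCCCCCCC1CO1
F3 | step 3 | (R)-2-undecyloxirane | CCCCCCCCCCC[C@@H]1CO1
F4 | step 3 | 3,5-dimethoxyphenylmagnesium bromide | COc1cc([Mg]Br)cc(OC)c1
F0 | step 7 | none | none
F5 | step 6 | 2-[(2R)-2-hydroxytridecyl]-6-methoxycyclohexa-2,5-diene-1,4-dione | CCCCCCCCCCC[C@H](CC1=CC(=O)C=C(OC)C1=O)O
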